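**Strategy.** Everything rests on a [3+3] construction of ring C of the bottom epicatechin unit: C3–C4 and O1–C8a are made in one flask by C-benzylation of the O,C-dianion of an (R)-α-hydroxy dithiane, then SNAr closure of the remaining alkoxide onto the ring-A fluoride. The step exploits the 1,3-relationship of O1 and C3 and the two meta oxygens (C5, C7) of ring A, which make C8a SNAr-competent; the dithiane at C3 replaces the 3-oxygen so that only O1 can close. Unmasking and cis-selective reduction give tetra-O-benzyl-epicatechin, which supplies three units; bromo-capped, orthogonally activated flavanyl couplings with a catechin block then assemble the tetramer.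

Key step: step 6

Remark: in the target every C2 is R; flavan numbering (O1, C2, C3, C4, C4a, C5–C8, C8a) is used throughout, and the 3-hydroxyl groups stay free in all couplings.

**Step 1**
Reactants: 1 1,3,5-trifluorobenzene
Product: 2 1,3-bis(benzyloxy)-5-fluorobenzene
Conditions: BnOH (2.1 equiv), NaH (2.2 equiv), NMP, 0 → 80 °C
Reagents that add atoms: benzyl alcohol OCc1ccccc1
Why: Two successive SNAr displacements by benzyloxide; each alkoxy group slows the next substitution, so the third fluoride should survive.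

**Step 2**
Reactants: 2 1,3-bis(benzyloxy)-5-fluorobenzene
Product: 5 [2,4-bis(benzyloxy)-6-fluorophenyl]methanol, via aryllithium 3 (not isolated), via aldehyde 4 (not isolated)
Conditions: n-BuLi, THF, −78 °C; DMF, −78 → 0 °C; then MeOH, NaBH4, 0 °C
Reagents that add atoms: N,N-dimethylformamide CN(C)C=O
Why: Directed ortho-lithiation at the C–H flanked by fluorine and a benzyloxy group, formylation and in situ borohydride reduction; the low temperature should prevent loss of LiF to an aryne.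

**Step 3**
Reactants: 5 [2,4-bis(benzyloxy)-6-fluorophenyl]methanol
Product: 7 1,5-bis(benzyloxy)-2-(chloromethyl)-3-fluorobenzene, via mesylate 6 (not isolated)
Conditions: MsCl, Et3N, CH2Cl2, 0 °C → rt; used crude
Reagents that add atoms: methanesulfonyl chloride CS(=O)(=O)Cl
Why: Mesylation of the electron-rich benzylic alcohol followed by in situ displacement by chloride should give the labile benzylic chloride.

**Step 4**
Reactants: 8 methyl 3,4-bis(benzyloxy)benzoate
Product: 9 [3,4-bis(benzyloxy)phenyl](1,3-dithian-2-yl)methanone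
Conditions: 1,3-dithiane (2.2 equiv), n-BuLi (2.1 equiv), THF, −30 °C; then 8, −78 → −20 °C; aq. NH4Cl
Reagents that add atoms: 1,3-dithiane C1CSCSC1
Why: Corey–Seebach acylation; the acidic 2-acyl dithiane is deprotonated by the second equivalent of anion, which should prevent over-addition.

**Step 5**
Reactants: 9 [3,4-bis(benzyloxy)phenyl](1,3-dithian-2-yl)methanone
Product: 10 (R)-[3,4-bis(benzyloxy)phenyl](1,3-dithian-2-yl)methanol
Conditions: 2-methyl-CBS-oxazaborolidine (0.2 equiv, the enantiomer that furnishes the drawn configuration), BH3·SMe2, THF, −20 °C; MeOH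
Reagents that add atoms: none
Why: Corey–Bakshi–Shibata reduction; with the 1,3-dithian-2-yl group acting as the larger substituent one enantiomer of the catalyst should give the (R)-carbinol, which becomes C2 of the flavan (the sense of induction is to be established on the first run).

**Step 6**
Reactants: 10 (R)-[3,4-bis(benzyloxy)phenyl](1,3-dithian-2-yl)methanol; 7 1,5-bis(benzyloxy)-2-(chloromethyl)-3-fluorobenzene
Product: 13 (2R)-5,7-bis(benzyloxy)-2-[3,4-bis(benzyloxy)phenyl]spiro[chromane-3,2'-[1,3]dithiane], via dianion 11 (not isolated), via lithium alkoxide 12 (not isolated)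
Conditions: n-BuLi (2.1 equiv), TMEDA, THF, −30 °C; 7, −78 → 0 °C; then DMPU, 60 °C
Reagents that add atoms: none
Why: Double deprotonation gives the O,C-dianion, whose dithiane carbanion (the future C3) is alkylated by the benzylic chloride (SN2, C3–C4), after which the remaining lithium alkoxide (O1) displaces fluoride at C8a by addition–elimination (O1–C8a). The closest known reaction types are the Corey–Seebach alkylation of lithiated dithianes, the tandem SN2–SNAr annulation of 2-fluorobenzyl halides with C,O-dinucleophiles, and alkoxide SNAr closure of the flavan pyran ring on 3,5-dialkoxyfluoroarenes. The ring closes in a 6-exo-trig mode through a Meisenheimer intermediate, helped by the gem-disubstituent effect of the spiro dithiane. No new stereocenter is formed: C3 is a spiro dithioketal carbon, and C2 keeps its (R) configuration because its C–O bond is never broken. The step needs C- over O-alkylation, which the far more nucleophilic carbanion should secure, and closure through O1 only, which the dithiane secures by replacing the 3-oxygen (no enolate, no competing five-membered ring); the single C–F bond, activated inductively by the two meta benzyloxy groups, fixes the site of arylation.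

**Step 7**
Reactants: 13 (2R)-5,7-bis(benzyloxy)-2-[3,4-bis(benzyloxy)phenyl]spiro[chromane-3,2'-[1,3]dithiane]
Product: 14 (2R)-5,7-bis(benzyloxy)-2-[3,4-bis(benzyloxy)phenyl]chroman-3-one
Conditions: MeI (excess), CaCO3, MeCN/H2O 9:1, 40 °C
Reagents that add atoms: water O
Why: Alkylative dethioacetalization (S-methylation, then hydrolysis) under buffered conditions should free the ketone without enolization at C2.

**Step 8**
Reactants: 14 (2R)-5,7-bis(benzyloxy)-2-[3,4-bis(benzyloxy)phenyl]chroman-3-one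
Product: 15 5,7,3',4'-tetra-O-benzyl-(−)-epicatechin, (2R,3R)
Conditions: LiBH(s-Bu)3 (L-Selectride), LiBr, THF, −78 °C; aq. NH4Cl
Reagents that add atoms: none
Why: The bulky hydride should attack the ketone from the face opposite the C2 aryl group, giving the 2,3-cis alcohol (3R) by substrate control.

**Step 9**
Reactants: 15 5,7,3',4'-tetra-O-benzyl-(−)-epicatechin
Product: 16 5,7,3',4'-tetra-O-benzyl-4β-(2-ethoxyethoxy)epicatechin
Conditions: DDQ (2 equiv), 2-ethoxyethanol (5 equiv), CH2Cl2, rt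
Reagents that add atoms: 2-ethoxyethanol CCOCCO
Why: DDQ abstracts hydride from the benzylic C4 activated by ring A, and the alcohol traps the cation trans to the C2 aryl group (benzylic oxidation).

**Step 10**
Reactants: 16 5,7,3',4'-tetra-O-benzyl-4β-(2-ethoxyethoxy)epicatechin
Product: 17 8-bromo-5,7,3',4'-tetra-O-benzyl-4β-(2-ethoxyethoxy)epicatechin
Conditions: NBS (1.0 equiv), CH2Cl2, −78 → 0 °C
Reagents that add atoms: N-bromosuccinimide O=C1CCC(=O)N1Br
Why: Electrophilic aromatic bromination should occur at C8, the more accessible and more nucleophilic position of ring A, and caps it for later regiocontrol.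

**Step 11**
Reactants: 17 8-bromo-5,7,3',4'-tetra-O-benzyl-4β-(2-ethoxyethoxy)epicatechin
Product: 18 8-bromo-5,7,3',4'-tetra-O-benzyl-4β-[(2,6-dimethylphenyl)sulfanyl]epicatechin
Conditions: 2,6-dimethylbenzenethiol (3 equiv), BF3·OEt2, CH2Cl2, −78 → −30 °C
Reagents that add atoms: 2,6-dimethylbenzenethiol Cc1cccc(C)c1S
Why: Lewis acid ionization of the C4 ether and capture of the flavanyl cation by the thiol trans to the 3-hydroxyl (thiolysis) should install a leaving group that is inert to hard Lewis acids.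

**Step 12**
Reactants: 19 (+)-catechin
Product: 20 5,7,3',4'-tetra-O-benzyl-(+)-catechin
Conditions: BnBr (4.4 equiv), K2CO3, DMF, rt
Reagents that add atoms: benzyl bromide BrCc1ccccc1
Why: Williamson etherification of the four phenols; carbonate does not deprotonate the secondary 3-hydroxyl, which should stay free.

**Step 13**
Reactants: 20 5,7,3',4'-tetra-O-benzyl-(+)-catechin
Product: 21 5,7,3',4'-tetra-O-benzyl-4β-(2-ethoxyethoxy)catechin (2,4-trans, 3,4-cis)
Conditions: DDQ (2 equiv), 2-ethoxyethanol (5 equiv), CH2Cl2, rt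
Reagents that add atoms: 2-ethoxyethanol CCOCCO
Why: The same benzylic oxidation as in step 9; the C4 configuration is of no consequence because it is lost on ionization.

**Step 14**
Reactants: 21 5,7,3',4'-tetra-O-benzyl-4β-(2-ethoxyethoxy)catechin
Product: 22 8-bromo-5,7,3',4'-tetra-O-benzyl-4β-(2-ethoxyethoxy)catechin
Conditions: NBS (1.0 equiv), CH2Cl2, −78 → 0 °C
Reagents that add atoms: N-bromosuccinimide O=C1CCC(=O)N1Br
Why: C8-selective electrophilic bromination; the bromine should keep the electrophile from condensing with itself.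

**Step 15**
Reactants: 22 8-bromo-5,7,3',4'-tetra-O-benzyl-4β-(2-ethoxyethoxy)catechin; 18 8-bromo-5,7,3',4'-tetra-O-benzyl-4β-[(2,6-dimethylphenyl)sulfanyl]epicatechin
Product: 23 [8-bromo-tetra-O-benzyl-catechin]-(4α→6)-[8-bromo-4β-(2,6-dimethylphenylsulfanyl)-tetra-O-benzyl-epicatechin]
Conditions: BF3·OEt2, CH2Cl2, −78 → −40 °C
Reagents that add atoms: none
Why: The hard Lewis acid ionizes only the C4 ether of 22, and the catechin cation should be attacked by C6 of 18 (the only free ring-A position, C8 being bromo-capped) anti to the 3-hydroxyl to give the 3,4-trans (4α) bond, while the thioether stays intact (Friedel–Crafts-type flavanylation with orthogonal activation).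

**Step 16**
Reactants: 16 5,7,3',4'-tetra-O-benzyl-4β-(2-ethoxyethoxy)epicatechin; 15 5,7,3',4'-tetra-O-benzyl-(−)-epicatechin
Product: 24 octa-O-benzyl-epicatechin-(4β→8)-epicatechin
Conditions: Yb(OTf)3, CH2Cl2, rt; 15 in slight excess
Reagents that add atoms: none
Why: Lewis acid-mediated flavanyl cation formation and attack by C8 of 15, the most nucleophilic ring-A position, trans to the 3-hydroxyl (4β); the excess of 15 should suppress self-condensation of the uncapped electrophile, whose C8 must stay free for step 17.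

**Step 17**
Reactants: 23 thioether dimer; 24 octa-O-benzyl-epicatechin-(4β→8)-epicatechin
Product: 25 protected dibromo tetramer
Conditions: iodine (I2), Ag2O, THF, −78 → 0 °C
Reagents that add atoms: none
Why: Thiophilic (soft) activation should turn the thioether into the C4 cation of the central epicatechin unit, which is attacked by C8 of the upper ring A of 24 trans to the 3-hydroxyl (4β); both upper units of 23 are bromo-capped and cannot act as nucleophiles.

**Step 18**
Reactants: 25 protected dibromo tetramer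
Product: 26 CNP0228086.1
Conditions: H2 (1 atm), Pd(OH)2/C, NaOAc, THF/MeOH/H2O, rt; Sephadex LH-20
Reagents that add atoms: none
Why: Hydrogenolysis should cleave the sixteen benzyl ethers and both aryl–bromine bonds, and the acetate buffer keeps HBr from cleaving the acid-labile interflavan bonds.

**Compound list**

1 | 1,3,5-trifluorobenzene | Fc1cc(F)cc(F)c1 | starting material
2 | 1,3-bis(benzyloxy)-5-fluorobenzene | Fc1cc(OCc2ccccc2)cc(OCc2ccccc2)c1 | intermediate
3 | [2,4-bis(benzyloxy)-6-fluorophenyl]lithium | [Li]c1c(F)cc(OCc2ccccc2)cc1OCc1ccccc1 | intermediate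
4 | 2,4-bis(benzyloxy)-6-fluorobenzaldehyde | O=Cc1c(F)cc(OCc2ccccc2)cc1OCc1ccccc1 | intermediate
5 | [2,4-bis(benzyloxy)-6-fluorophenyl]methanol | OCc1c(F)cc(OCc2ccccc2)cc1OCc1ccccc1 | intermediate
6 | [2,4-bis(benzyloxy)-6-fluorophenyl]methyl methanesulfonate | CS(=O)(=O)OCc1c(F)cc(OCc2ccccc2)cc1OCc1ccccc1 | intermediate
7 | 1,5-bis(benzyloxy)-2-(chloromethyl)-3-fluorobenzene | ClCc1c(F)cc(OCc2ccccc2)cc1OCc1ccccc1 | intermediate
8 | methyl 3,4-bis(benzyloxy)benzoate | COC(=O)c1ccc(OCc2ccccc2)c(OCc2ccccc2)c1 | starting material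
9 | [3,4-bis(benzyloxy)phenyl](1,3-dithian-2-yl)methanone | O=C(c1ccc(OCc2ccccc2)c(OCc2ccccc2)c1)C1SCCCS1 | intermediate
10 | (R)-[3,4-bis(benzyloxy)phenyl](1,3-dithian-2-yl)methanol | O[C@H](c1ccc(OCc2ccccc2)c(OCc2ccccc2)c1)C1SCCCS1 | intermediate
11 | dilithium O,C-dianion of 10 (lithium alkoxide and 2-lithio-dithiane) | [Li+].[Li+].[O-][C@H](c1ccc(OCc2ccccc2)c(OCc2ccccc2)c1)[C-]1SCCCS1 | intermediate
12 | lithium (R)-[3,4-bis(benzyloxy)phenyl]{2-[2,4-bis(benzyloxy)-6-fluorobenzyl]-1,3-dithian-2-yl}methanolate | [Li+].[O-][C@H](c1ccc(OCc2ccccc2)c(OCc2ccccc2)c1)C1(Cc2c(F)cc(OCc3ccccc3)cc2OCc2ccccc2)SCCCS1 | intermediate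
13 | (2R)-5,7-bis(benzyloxy)-2-[3,4-bis(benzyloxy)phenyl]spiro[chromane-3,2'-[1,3]dithiane] | c1ccccc1COc2cc(OCc3ccccc3)c4c(c2)O[C@H](c2ccc(OCc5ccccc5)c(OCc5ccccc5)c2)C5(SCCCS5)C4 | intermediate
14 | (2R)-5,7-bis(benzyloxy)-2-[3,4-bis(benzyloxy)phenyl]chroman-3-one | c1ccccc1COc2cc(OCc3ccccc3)c4c(c2)O[C@H](c2ccc(OCc5ccccc5)c(OCc5ccccc5)c2)C(=O)C4 | intermediate
15 | 5,7,3',4'-tetra-O-benzyl-(−)-epicatechin, (2R,3R) | c1ccccc1COc2cc(OCc3ccccc3)c4c(c2)O[C@H](c2ccc(OCc5ccccc5)c(OCc5ccccc5)c2)[C@H](O)C4 | intermediate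
16 | 5,7,3',4'-tetra-O-benzyl-4β-(2-ethoxyethoxy)epicatechin | c1ccccc1COc2cc(OCc3ccccc3)c4c(c2)O[C@H](c2ccc(OCc5ccccc5)c(OCc5ccccc5)c2)[C@H](O)[C@H]4OCCOCC | intermediate
17 | 8-bromo-5,7,3',4'-tetra-O-benzyl-4β-(2-ethoxyethoxy)epicatechin | c1ccccc1COc2cc(OCc3ccccc3)c4c(c2Br)O[C@H](c2ccc(OCc5ccccc5)c(OCc5ccccc5)c2)[C@H](O)[C@H]4OCCOCC | intermediate
18 | 8-bromo-5,7,3',4'-tetra-O-benzyl-4β-[(2,6-dimethylphenyl)sulfanyl]epicatechin | c1ccccc1COc2cc(OCc3ccccc3)c4c(c2Br)O[C@H](c2ccc(OCc5ccccc5)c(OCc5ccccc5)c2)[C@H](O)[C@H]4Sc2c(C)cccc2C | intermediate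
19 | (+)-catechin, (2R,3S) | Oc1cc(O)c2c(c1)O[C@H](c1ccc(O)c(O)c1)[C@@H](O)C2 | starting material
20 | 5,7,3',4'-tetra-O-benzyl-(+)-catechin | c1ccccc1COc2cc(OCc3ccccc3)c4c(c2)O[C@H](c2ccc(OCc5ccccc5)c(OCc5ccccc5)c2)[C@@H](O)C4 | intermediate
21 | 5,7,3',4'-tetra-O-benzyl-4β-(2-ethoxyethoxy)catechin | c1ccccc1COc2cc(OCc3ccccc3)c4c(c2)O[C@H](c2ccc(OCc5ccccc5)c(OCc5ccccc5)c2)[C@@H](O)[C@H]4OCCOCC | intermediate
22 | 8-bromo-5,7,3',4'-tetra-O-benzyl-4β-(2-ethoxyethoxy)catechin | c1ccccc1COc2cc(OCc3ccccc3)c4c(c2Br)O[C@H](c2ccc(OCc5ccccc5)c(OCc5ccccc5)c2)[C@@H](O)[C@H]4OCCOCC | intermediate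
23 | [8-bromo-tetra-O-benzyl-catechin]-(4α→6)-[8-bromo-4β-(2,6-dimethylphenylsulfanyl)-tetra-O-benzyl-epicatechin] | O(Cc9ccccc9)c1cc(OCc9ccccc9)c2c(c1Br)O[C@H](c1ccc(OCc9ccccc9)c(OCc9ccccc9)c1)[C@@H](O)[C@@H]2c1c(OCc9ccccc9)c(Br)c2c(c1OCc9ccccc9)[C@H](Sc1c(C)cccc1C)[C@@H](O)[C@@H](c1ccc(OCc9ccccc9)c(OCc9ccccc9)c1)O2 | intermediate
24 | octa-O-benzyl-epicatechin-(4β→8)-epicatechin | c1c(OCc9ccccc9)cc(OCc9ccccc9)c3c1O[C@H](c1ccc(OCc9ccccc9)c(OCc9ccccc9)c1)[C@H](O)[C@H]3c1c(OCc9ccccc9)cc(OCc9ccccc9)c3c1O[C@H](c1ccc(OCc9ccccc9)c(OCc9ccccc9)c1)[C@H](O)C3 | intermediate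
25 | hexadeca-O-benzyl-8,8'-dibromo tetramer (8-bromo at the catechin unit and at the 6-linked epicatechin unit) | O(Cc9ccccc9)c1cc(OCc9ccccc9)c2c(c1Br)O[C@H](c1ccc(OCc9ccccc9)c(OCc9ccccc9)c1)[C@@H](O)[C@@H]2c1c(OCc9ccccc9)c(Br)c2c(c1OCc9ccccc9)[C@H](c1c(OCc9ccccc9)cc(OCc9ccccc9)c3c1O[C@H](c1ccc(OCc9ccccc9)c(OCc9ccccc9)c1)[C@H](O)[C@H]3c1c(OCc9ccccc9)cc(OCc9ccccc9)c3c1O[C@H](c1ccc(OCc9ccccc9)c(OCc9ccccc9)c1)[C@H](O)C3)[C@@H](O)[C@@H](c1ccc(OCc9ccccc9)c(OCc9ccccc9)c1)O2 | intermediate
26 | CNP0228086.1 | Oc1cc(O)c2c(c1)O[C@H](c1ccc(O)c(O)c1)[C@@H](O)[C@@H]2c1c(O)cc2c(c1O)[C@H](c1c(O)cc(O)c3c1O[C@H](c1ccc(O)c(O)c1)[C@H](O)[C@H]3c1c(O)cc(O)c3c1O[C@H](c1ccc(O)c(O)c1)[C@H](O)C3)[C@@H](O)[C@@H](c1ccc(O)c(O)c1)O2 | target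

**Step count and risks**

Total step count: 18. Longest linear sequence: 12 steps (1, 2, 3, 6, 7, 8, 9, 10, 11, 15, 17, 18).

Steps most likely to fail:

1. Step 6. Dianion formation from 10 may be incomplete, the lithium alkoxide 12 may fragment by retro-addition, or the SNAr closure on the unactivated fluoroarene may be slower than decomposition. Fallback, from 10 back to 13: the annulation is run stepwise with the oxygen masked. Compound 10 is silylated (TESCl, imidazole, DMF) to the triethylsilyl ether F1. F1 is lithiated (n-BuLi, THF, −30 °C) and alkylated with 7 to the C-benzylated silyl ether F2. Fluoride (TBAF, THF) liberates the alcohol F3, and the potassium alkoxide of F3 (KH, DMF, 60 °C) closes the ring by SNAr to give 13.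

2. Step 15. C6 of the brominated, sulfur-bearing nucleophile 18 may be too unreactive, so that the cation decomposes or the 3-hydroxyl is alkylated instead of carbon. Fallback, from 15 back to 25: the sulfur handle is dropped and the leaving group is installed after the 4→6 bond. Compound 15 is brominated (NBS, CH2Cl2, −78 °C) to 8-bromo-tetra-O-benzyl-epicatechin F4, which is coupled with 22 (BF3·OEt2, CH2Cl2, −78 °C) to the 4α→6 dimer F5. Benzylic oxidation of the lower unit of F5 (DDQ, 2-ethoxyethanol, CH2Cl2) gives the 4β-(2-ethoxyethoxy) dimer F6, which is condensed with 24 (Yb(OTf)3, CH2Cl2) to give 25.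

3. Step 17. The iodine-based thiophile may halogenate C8 of 24 faster than it ionizes the thioether, or the hindered dimeric cation may be lost before it is captured. Fallback, from 23 back to 25: the leaving group is exchanged before the coupling. Compound 23 is treated with Hg(OAc)2 in AcOH/CH2Cl2 to give the 4β-acetate dimer F7, which is ionized with BF3·OEt2 (CH2Cl2, −78 °C) in the presence of 24 to give 25.

**Further compounds**

F1 | step 6 | (R)-[3,4-bis(benzyloxy)phenyl](1,3-dithian-2-yl)methyl triethylsilyl ether | CC[Si](CC)(CC)O[C@H](c1ccc(OCc2ccccc2)c(OCc2ccccc2)c1)C1SCCCS1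
F2 | step 6 | triethylsilyl ether of (R)-[3,4-bis(benzyloxy)phenyl]{2-[2,4-bis(benzyloxy)-6-fluorobenzyl]-1,3-dithian-2-yl}methanol | CC[Si](CC)(CC)O[C@H](c1ccc(OCc2ccccc2)c(OCc2ccccc2)c1)C1(Cc2c(F)cc(OCc3ccccc3)cc2OCc2ccccc2)SCCCS1
F3 | step 6 | (R)-[3,4-bis(benzyloxy)phenyl]{2-[2,4-bis(benzyloxy)-6-fluorobenzyl]-1,3-dithian-2-yl}methanol | O[C@H](c1ccc(OCc2ccccc2)c(OCc2ccccc2)c1)C1(Cc2c(F)cc(OCc3ccccc3)cc2OCc2ccccc2)SCCCS1
F4 | step 15 | 8-bromo-5,7,3',4'-tetra-O-benzyl-(−)-epicatechin | c1ccccc1COc2cc(OCc3ccccc3)c4c(c2Br)O[C@H](c2ccc(OCc5ccccc5)c(OCc5ccccc5)c2)[C@H](O)C4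
F5 | step 15 | [8-bromo-tetra-O-benzyl-catechin]-(4α→6)-[8-bromo-tetra-O-benzyl-epicatechin] | O(Cc9ccccc9)c1cc(OCc9ccccc9)c2c(c1Br)O[C@H](c1ccc(OCc9ccccc9)c(OCc9ccccc9)c1)[C@@H](O)[C@@H]2c1c(OCc9ccccc9)c(Br)c2c(c1OCc9ccccc9)C[C@@H](O)[C@@H](c1ccc(OCc9ccccc9)c(OCc9ccccc9)c1)O2
F6 | step 15 | [8-bromo-tetra-O-benzyl-catechin]-(4α→6)-[8-bromo-4β-(2-ethoxyethoxy)-tetra-O-benzyl-epicatechin] | O(Cc9ccccc9)c1cc(OCc9ccccc9)c2c(c1Br)O[C@H](c1ccc(OCc9ccccc9)c(OCc9ccccc9)c1)[C@@H](O)[C@@H]2c1c(OCc9ccccc9)c(Br)c2c(c1OCc9ccccc9)[C@H](OCCOCC)[C@@H](O)[C@@H](c1ccc(OCc9ccccc9)c(OCc9ccccc9)c1)O2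
F7 | step 17 | [8-bromo-tetra-O-benzyl-catechin]-(4α→6)-[4β-acetoxy-8-bromo-tetra-O-benzyl-epicatechin] | O(Cc9ccccc9)c1cc(OCc9ccccc9)c2c(c1Br)O[C@H](c1ccc(OCc9ccccc9)c(OCc9ccccc9)c1)[C@@H](O)[C@@H]2c1c(OCc9ccccc9)c(Br)c2c(c1OCc9ccccc9)[C@H](OC(C)=O)[C@@H](O)[C@@H](c1ccc(OCc9ccccc9)c(OCc9ccccc9)c1)O2
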